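- I decided to reckon this flask from one concentration, which I called the working catalyst c(work): the precatalyst charged minus the impurity charged, 7.50 mM. Each impurity takes one catalyst, and c(impurity) lay below the precatalyst charge.

all flasks: left-handed substrate 0.086 M; right-handed substrate 0.086 M; precatalyst 10 mol%; impurity 1.1 mM
- midnight: partner 1.5 equiv; run made earlier
- spring: partner 6 equiv; run made earlier
- flask: partner 3.00 equiv; time 12 min

- midnight (time / min: left-handed substrate / %, right-handed substrate / %, left-handed product / %): 0.833: 51.3, 50.1, 1.4; 2.00: 48.3, 50.6, 0; 4.00: 50.5, 49.8, 0.3; 10.0: 49.5, 49.6, 1.5
- spring (time / min: left-handed substrate / %, right-handed substrate / %, left-handed product / %): 2.50: 46.3, 50.1, 2.7; 5.00: 43.8, 50.0, 4.1; 8.00: 40.1, 48.5, 10.0; 10.0: 36.9, 47.5, 13.4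

(standard deviation of a reading: 1 percentage point)

* part of the left-handed substrate and right-handed substrate charged together that has reacted at 12 min
* excess of left-handed product over right-handed product in the product at 12 min
* excess of right-handed substrate over left-handed substrate among what is left of the two at 12 min

- free catalyst is single-handed; left-handed substrate and right-handed substrate are mirror images of each other, charged as a racemate, each of them at the stated concentration
- reactions considered so far: partner + free catalyst + right-handed substrate -> free catalyst + right-handed product; left-handed product <-> right-handed product; free catalyst + impurity -> spent catalyst; partner + free catalyst + left-handed substrate -> free catalyst + left-handed product; partner + precatalyst -> free catalyst + spent reagent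
- an excess is the difference of the two amounts in percent of their sum
- an excess is below zero if the other one leads

- Partner stood in excess over left-handed substrate, and c(work) was equal in the spring run and this flask, so I treated the loss of left-handed substrate as pseudo-first-order, with a constant proportional to c(partner).
- The spring readings at 5.00 min and 10.0 min gave a constant of 0.0343 min⁻¹, and their line started at 1.14 min, a lag I took as the partner-driven release of free catalyst.
- Scaling both by c(partner) gave this flask 0.0171 min⁻¹ and a lag of 2.28 min, so 84.6% of the left-handed substrate should remain at 12 min.
- The selectivity factor, the ratio of the two substrates' logarithmic losses, read 5.92 from the last spring reading, which gave eP 69.4% with no racemisation counted.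
- That was the weak link, a right-handed loss of 2.5 percentage points against a scatter of 1 point. Summing the logarithms over the spring readings together, I read 9.20, so 98.2% of the right-handed substrate should remain, and I committed to c 8.57%, eP 79.1%, eS 7.44%.
- The forecast differed, with c 7%, eP 69% and eS 5.1%, its eP below mine, on the ground that “the selectivity is about 6–7, giving a product excess near 70%”.
- The flask gave c 8.12%, eP 78.9% and eS 7.07%.

    partner + free catalyst + right-handed substrate → free catalyst + right-handed product (k = 0.920 L² mol⁻² min⁻¹)
    left-handed product ⇌ right-handed product (k = 0.00130 min⁻¹)
    free catalyst + impurity → spent catalyst (k = 710 L mol⁻¹ min⁻¹)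
    partner + free catalyst + left-handed substrate → free catalyst + left-handed product (k = 8.90 L² mol⁻² min⁻¹)
    partner + precatalyst → free catalyst + spent reagent (k = 1.90 L mol⁻¹ min⁻¹)

- In this flask the release of free catalyst had half of its turnover up to 12 min behind it by 1.42 min, sooner than the 12 min, and at 12.0 min free catalyst stood at 86.8% of the catalyst charged, against 87.2% from c(work). In the neighbour charged with 40 mol% of precatalyst, c(work) comes to 33.3 mM, or 96.8% of its catalyst charged, and at 12.0 min that neighbour held 95.9% as free catalyst, 0.853% as precatalyst and 3.20% as spent catalyst.

The earlier runs and the new flask are calculated from invented constants; the scatter is artificial.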